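The labdane core is traced back to the acyclic all-E trienone 1, (5E,9E)-farnesylacetone. A chiral proton source attacks C3, and one cascade forms C4–C5 (ring A), C9–C10 (ring B) and O–C8 (dihydropyran ring C). This sets C5, C10, C9 and C8 at once and gives enol ether 2, sclareol oxide. The step exploits the fact that the trans-fused rings A and B, the quaternary C10 methyl, the equatorial C9 chain and the equatorial C8 oxygen are the anti-addition pattern of a chair–chair folded E,E-polyene whose C13 carbonyl oxygen can close a six-membered ring onto C8. Hydrolysis, two-carbon homologation, catalyst-controlled hydrogenation (C13) and acylation complete the target.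

Key step: step 1

Assumption (labdane numbering throughout): the target is the (5S,8R,9R,10S,13S)-labdane of the sclareol series; the (R)-configured SnCl4–binaphthol acid is taken to give this series by analogy with hydroxyl-terminated polyprenoids (the (S)-ligand would be used if the sense proved opposite), and 1 is bought geometrically pure.

Step 1
Reactants: 1 (5E,9E)-farnesylacetone
Product: 2 sclareol oxide [(5S,8R,9R,10S)-8,13-epoxy-14,15-dinorlabd-12-ene]
Conditions: SnCl4 (2.0 equiv), (R)-2'-methoxy-1,1'-binaphthalen-2-ol (2.2 equiv), toluene, −78 °C; then aq NaHCO3
Reagents that add atoms: none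
Why: Proposed new method: the SnCl4-bound binaphthol hydroxyl is a strong chiral proton donor that should protonate the terminal alkene of 1 at C3, after which the C4 cation is attacked by C5=C10 (6-endo, ring A), the C10 cation by C8=C9 (6-endo, ring B) and the C8 cation by the carbonyl oxygen (6-endo with respect to C8=C9, ring C), the oxocarbenium ion then losing H-12 to give the enol ether. The closest known reactions are polyene cyclizations induced by this type of Lewis acid-assisted chiral Brønsted acid with hydroxyl and arene terminators, and the racemic strong-acid closure of this same ketone, so only the pairing of chiral acid and ketone terminator is untested. C5 is set by the enantioface of C5=C10 that the chiral acid selects as it delivers the proton; C10 and C9 follow from the E geometry of both alkenes in a chair–chair fold (antiperiplanar additions, hence trans ring fusion and equatorial C9 chain); C8 follows from equatorial attack of oxygen anti to the new C9–C10 bond. The step needs protonation at the isopropylidene end in preference to the internal alkenes and the carbonyl; that end is the most accessible and the farthest from the carbonyl, an acid-bound ketone has no easy Prins path (closure onto C9 would give a four-membered ring, onto C8 a secondary cation), and two equivalents of acid allow for one being held by the carbonyl. The free ketone is kept as terminator because a ketal or enol ether would be ionized or protonated before the alkene, and every terminated form (endo or exo enol ether, hemiketal, ketol) converges in step 2.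

Step 2
Reactants: 2 sclareol oxide
Product: 4 8α-hydroxy-14,15-dinorlabdan-13-one (ketol), via cyclic hemiketal 3 (not isolated)
Conditions: 0.5 M aq HCl, THF, 0 °C to rt; NaHCO3 before concentration
Reagents that add atoms: water, O
Why: Enol ether hydrolysis, in which protonation at C12 gives the ring C oxocarbenium ion, water adds at C13 to give hemiketal 3 and ring–chain opening releases the δ-hydroxy ketone, while dilute acid and neutralization before concentration keep the tertiary C8 alcohol from eliminating or re-closing and no stereocentre is touched.

Step 3
Reactants: 4 8α-hydroxy-14,15-dinorlabdan-13-one; 5 triethyl phosphonoacetate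
Product: 6 ethyl (13E)-8α-hydroxylabd-13-en-15-oate
Conditions: (EtO)2P(O)CH2CO2Et (2.8 equiv), NaH (2.5 equiv), THF, 0 to 60 °C; chromatography
Reagents that add atoms: triethyl phosphonoacetate (compound 5), CCOC(=O)CP(=O)(OCC)OCC
Why: Horner–Wadsworth–Emmons olefination of a methyl ketone, in which reversible addition and syn elimination should place the ester trans to the larger C12 chain (13E), the phosphonate being kept in excess over NaH so that the far less acidic tertiary hydroxyl stays protonated and does not add to C13, and the minor 13Z ester being removed by chromatography.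

Step 4
Reactants: 6 ethyl (13E)-8α-hydroxylabd-13-en-15-oate
Product: 7 (13E)-labd-13-ene-8α,15-diol
Conditions: i-Bu2AlH (3.5 equiv), CH2Cl2, −78 to 0 °C; aq KNaC4H4O6
Reagents that add atoms: none
Why: 1,2-Reduction of an α,β-unsaturated ester with i-Bu2AlH gives the allylic alcohol without touching the trisubstituted alkene or its E geometry, the tertiary hydroxyl only consuming one hydride as its aluminium alkoxide.

Step 5
Reactants: 7 (13E)-labd-13-ene-8α,15-diol
Product: 8 (13S)-labdane-8α,15-diol
Conditions: Ru(OAc)2[(R)-BINAP] (1 mol %), H2 (100 atm), MeOH, 20 °C
Reagents that add atoms: none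
Why: Noyori asymmetric hydrogenation of an allylic alcohol, in which the C15 hydroxyl binds ruthenium and the (R)-BINAP ligand delivers H2 to the C13 face that converts an E-configured 3-methyl allylic alcohol into the 13S product (the sense of geraniol to (S)-citronellol), so C13 is set by the catalyst independently of the remote ring stereocentres, and material from the minor antipode of step 1 becomes a diastereomer that recrystallization of 8 should remove.

Step 6
Reactants: 8 (13S)-labdane-8α,15-diol; 9 3-phenylpropanoyl chloride
Product: 10 (13S)-8α-hydroxylabdan-15-yl 3-phenylpropanoate (target)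
Conditions: PhCH2CH2COCl (1.1 equiv), pyridine, CH2Cl2, 0 °C
Reagents that add atoms: 3-phenylpropanoyl chloride (compound 9), O=C(Cl)CCc1ccccc1
Why: Chemoselective esterification with an acyl chloride and pyridine, in which the primary C15 hydroxyl reacts at 0 °C while the hindered tertiary C8 hydroxyl is inert without an acyl-transfer catalyst, and the base captures HCl so that the tertiary alcohol does not ionize.

Compound list
1 | (5E,9E)-farnesylacetone, (5E,9E)-6,10,14-trimethylpentadeca-5,9,13-trien-2-one | CC(=O)CC/C=C(\C)CC/C=C(\C)CCC=C(C)C | starting material
2 | sclareol oxide, (5S,8R,9R,10S)-8,13-epoxy-14,15-dinorlabd-12-ene | CC1=CC[C@@H]2[C@@]3(C)CCCC(C)(C)[C@@H]3CC[C@@]2(C)O1 | intermediate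
3 | cyclic hemiketal, 8,13-epoxy-14,15-dinorlabdan-13-ol (either C13 epimer) | CC1(O)CC[C@@H]2[C@@]3(C)CCCC(C)(C)[C@@H]3CC[C@@]2(C)O1 | intermediate (not isolated)
4 | 8α-hydroxy-14,15-dinorlabdan-13-one (5S,8R,9R,10S) | CC(=O)CC[C@@H]1[C@@]2(C)CCCC(C)(C)[C@@H]2CC[C@@]1(C)O | intermediate
5 | triethyl phosphonoacetate | CCOC(=O)CP(=O)(OCC)OCC | starting material
6 | ethyl (13E)-8α-hydroxylabd-13-en-15-oate | CCOC(=O)/C=C(\C)CC[C@@H]1[C@@]2(C)CCCC(C)(C)[C@@H]2CC[C@@]1(C)O | intermediate
7 | (13E)-labd-13-ene-8α,15-diol | OC/C=C(\C)CC[C@@H]1[C@@]2(C)CCCC(C)(C)[C@@H]2CC[C@@]1(C)O | intermediate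
8 | (13S)-labdane-8α,15-diol | C[C@H](CCO)CC[C@@H]1[C@@]2(C)CCCC(C)(C)[C@@H]2CC[C@@]1(C)O | intermediate
9 | 3-phenylpropanoyl chloride | O=C(Cl)CCc1ccccc1 | starting material
10 | (5S,8R,9R,10S,13S)-8-hydroxylabdan-15-yl 3-phenylpropanoate | C[C@H](CCOC(=O)CCc1ccccc1)CC[C@@H]1[C@@]2(C)CCCC(C)(C)[C@@H]2CC[C@@]1(C)O | target

Total step count: 6. Longest linear sequence: 6 steps (1 → 2 → 4 → 6 → 7 → 8 → 10).

Steps most likely to fail

Step 1 (carries the label). The carbonyl may compete with the binaphthol ligand for SnCl4, leaving an achiral proton source and eroding enantioface selection. Proton loss after closure of ring A may also stop the cascade at monocyclic trienones. The fallback gives up the cyclization and takes the ring stereocentres from the chiral pool. It does not set out from a numbered compound: 1 and 2 are bypassed, and the start is commercial (−)-sclareol F1. It returns to the route at ketol 4. KMnO4 buffered with MgSO4 in aqueous acetone at 0–20 °C cleaves the C14=C15 vinyl group and oxidatively decarboxylates the resulting α-hydroxy acid. This is the classical degradation of this diol to the C18 hydroxy ketone, with rings A and B and C5, C8, C9 and C10 carried over unchanged.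

Step 3. The olefination may give poor E/Z control at C13=C14, and under base O-8 may add to C13 to close an 8,13-epoxy ester. The fallback sets out from ketol 4 and returns at allylic diol 7, so step 4 is bypassed and the alkene geometry is set by a syn carbometalation. LiN(i-Pr)2 (one extra equivalent for the C8 hydroxyl, THF, −78 °C) deprotonates the methyl group kinetically, and ClP(O)(OEt)2 traps the enolate as diethyl 8α-hydroxy-14,15-dinorlabd-13(16)-en-13-yl phosphate F2. Further LiN(i-Pr)2 eliminates phosphate to give 15,16-dinorlabd-13-yn-8α-ol F3. Zirconium-catalysed methylalumination (Me3Al, Cp2ZrCl2, CH2Cl2, rt; Negishi carboalumination) adds methyl to C13 and aluminium to the terminal carbon on the same side. Treatment of the alkenylalane with n-BuLi and (CH2O)n should then give 7 as the E isomer only.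

Step 5. Facial selection at C13 may be insufficient, or the alkene may migrate before hydrogen is delivered, which would give the C13 epimer. The fallback sets out from enoate 6 and returns at diol 8, bypassing steps 4 and 5, and sets C13 by hydride conjugate addition. A CuH catalyst made from CuCl, NaOt-Bu and p-Tol-BINAP with polymethylhydrosiloxane in toluene at rt reduces the (13E)-enoate to ethyl (13S)-8α-hydroxylabdan-15-oate F4. The ligand antipode is chosen on a model (E)-3-methyl enoate so that it gives 13S. LiAlH4 in THF at 0 °C then reduces F4 to 8.

Further compounds
F1 | step 1 | (−)-sclareol, (13R)-labd-14-ene-8α,13-diol | C=C[C@](C)(O)CC[C@@H]1[C@@]2(C)CCCC(C)(C)[C@@H]2CC[C@@]1(C)O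
F2 | step 3 | diethyl 8α-hydroxy-14,15-dinorlabd-13(16)-en-13-yl phosphate | C=C(OP(=O)(OCC)OCC)CC[C@@H]1[C@@]2(C)CCCC(C)(C)[C@@H]2CC[C@@]1(C)O
F3 | step 3 | 15,16-dinorlabd-13-yn-8α-ol | C#CCC[C@@H]1[C@@]2(C)CCCC(C)(C)[C@@H]2CC[C@@]1(C)O
F4 | step 5 | ethyl (13S)-8α-hydroxylabdan-15-oate | CCOC(=O)C[C@@H](C)CC[C@@H]1[C@@]2(C)CCCC(C)(C)[C@@H]2CC[C@@]1(C)O
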